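**Plan**

- Retrosynthesis: remove the three esters and the C15 silyl ether; cut C12–C13 (B-alkyl Suzuki–Miyaura) and C11=C12 (Wittig) back to a bicyclic dienal; cut C7–O (enolate hydroxylation); cut C5–C10 and C8–C9 together (intramolecular Diels–Alder); then cut C6–C7 (alkynyl addition to a lactone) and C1–C2 (vinylogous aldol).
- Enabling feature: ring B (C5–C10) is a cyclohexene with oxygen on C6 and the C8=C9 double bond. This is the cycloadduct of a 1-methoxy-3-silyloxy diene C5=C6–C7=C8 with a β-methyl enal C9=C10 after loss of methanol. C5 and C10 are joined by the chain C4–C3–C2–C1, so one cycloaddition closes rings A and B and creates the quaternary C10.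
- Forward: the linear chain is built by a vinylogous aldol, lactone opening with propynyllithium, methanol addition and silyl dienol ether formation. Rings A and B then form in one step, followed by the C9 side chain (Wittig, hydroboration/Suzuki–Miyaura), the C7 hydroxyl, C6 reduction and the acylations.
- Stereochemistry: C2 comes from the catalyst-controlled vinylogous aldol; C5 and C10 are relayed from C2 in the cycloaddition; C7 and C6 arise by α-face attack on ring B, whose β face is blocked by the axial C4 and C10 methyl groups; the 13E olefin comes from syn-hydrozirconation.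

Key step: step 11

Remark: labdane numbering is used for all ring compounds (C1–C10 decalin, gem-dimethyl on C4, methyl on C10 and C8, side chain C11–C16 on C9); the oxazaborolidinone antipode in step 4 is assumed to be the one that gives the (S) carbinol by Re-face attack and would be exchanged for its enantiomer if the sense proved opposite.

**Route**

Step 1
Reactants: 1 methyl 3,3-dimethylpent-4-enoate
Product: 3 methyl 5-hydroxy-3,3-dimethylpentanoate, via B-alkyl-9-BBN adduct 2 (not isolated)
Conditions: 9-BBN, THF, 0 °C to rt; then 30% H2O2, aq. NaOAc, 0 °C to rt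
Reagents that add atoms: hydrogen peroxide, OO
Why: Anti-Markovnikov hydroboration–oxidation of the neopentyl-type vinyl group should give the primary alcohol, and the buffered oxidation should spare the methyl ester and limit lactonization.

Step 2
Reactants: 3 methyl 5-hydroxy-3,3-dimethylpentanoate
Product: 4 methyl 3,3-dimethyl-5-oxopentanoate
Conditions: TEMPO (10 mol %), PhI(OAc)2, CH2Cl2, rt
Reagents that add atoms: none
Why: Nitroxyl-catalysed oxidation of a primary alcohol should stop cleanly at the aldehyde.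

Step 3
Reactants: 5 methyl 3-methylbut-2-enoate
Product: 6 tert-butyl[(1-methoxy-3-methylbuta-1,3-dien-1-yl)oxy]dimethylsilane
Conditions: LiN(iPr)2, TBSCl, THF/DMPU, −78 °C to rt
Reagents that add atoms: tert-butyldimethylsilyl chloride, CC(C)(C)[Si](C)(C)Cl
Why: γ-Deprotonation of the enoate gives the extended enolate, and O-silylation should give the silyl dienol ether (silyl ketene acetal formation).

Step 4
Reactants: 4 methyl 3,3-dimethyl-5-oxopentanoate; 6 tert-butyl[(1-methoxy-3-methylbuta-1,3-dien-1-yl)oxy]dimethylsilane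
Product: 8 methyl (2E)-4-[(2S)-4,4-dimethyl-6-oxooxan-2-yl]-3-methylbut-2-enoate, via hydroxy diester 7 (not isolated)
Conditions: B-phenyl oxazaborolidinone from N-tosyl-L-tryptophan and PhBCl2 (30 mol %), iPrOH (1.1 equiv), EtCN, −78 °C; then PPTS (cat.), toluene, 60 °C
Reagents that add atoms: none
Why: The catalytic enantioselective vinylogous Mukaiyama aldol reaction should join the γ-carbon of the dienolate to the Re face of the aldehyde, setting the (S) carbinol (C2) and the (E)-trisubstituted enoate, and the δ-hydroxy ester then lactonizes under the gem-dimethyl effect.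

Step 5
Reactants: 8 methyl (2E)-4-[(2S)-4,4-dimethyl-6-oxooxan-2-yl]-3-methylbut-2-enoate
Product: 9 methyl (2E,5S)-5-hydroxy-3,7,7-trimethyl-9-oxododec-2-en-10-ynoate
Conditions: LiC≡CCH3 (1.1 equiv), THF, −78 °C; AcOH quench at −78 °C
Reagents that add atoms: 1-propynyllithium, [Li]C#CC
Why: An alkynyllithium should add once to the δ-lactone (a stable lithium hemiketal until quench) to give the ynone, the lactone being far more electrophilic than the β,β-disubstituted enoate.

Step 6
Reactants: 9 methyl (2E,5S)-5-hydroxy-3,7,7-trimethyl-9-oxododec-2-en-10-ynoate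
Product: 10 methyl (2E,5S)-3,7,7-trimethyl-9-oxo-5-(triethylsilyloxy)dodec-2-en-10-ynoate
Conditions: TESCl, imidazole, DMF, 0 °C
Reagents that add atoms: chlorotriethylsilane, CC[Si](Cl)(CC)CC
Why: Silylation of the secondary alcohol should trap the open-chain hydroxy ynone and protect C2–OH with a group that can later be removed in the presence of the C15 silyl ether.

Step 7
Reactants: 10 methyl (2E,5S)-3,7,7-trimethyl-9-oxo-5-(triethylsilyloxy)dodec-2-en-10-ynoate
Product: 11 methyl (2E,5S,10E)-11-methoxy-3,7,7-trimethyl-9-oxo-5-(triethylsilyloxy)dodeca-2,10-dienoate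
Conditions: MeOH, PBu3 (10 mol %), CH2Cl2, rt
Reagents that add atoms: methanol, CO
Why: Phosphine-catalysed conjugate addition of methanol to the ynone should give the (E)-β-methoxy enone with unambiguous regiochemistry (oxa-Michael addition).

Step 8
Reactants: 11 methyl (2E,5S,10E)-11-methoxy-3,7,7-trimethyl-9-oxo-5-(triethylsilyloxy)dodeca-2,10-dienoate
Product: 12 methyl (2E,5R,8Z,10E)-9-(tert-butyldimethylsilyloxy)-11-methoxy-3,7,7-trimethyl-5-(triethylsilyloxy)dodeca-2,8,10-trienoate (C5 unchanged in space; the descriptor changes by priority only)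
Conditions: LiN(SiMe3)2, TBSCl, THF/DMPU, −78 °C
Reagents that add atoms: tert-butyldimethylsilyl chloride, CC(C)(C)[Si](C)(C)Cl
Why: Kinetic α'-deprotonation of the vinylogous ester at C5 with in situ O-silylation should give the 1-methoxy-3-silyloxy diene, the bulky C4 substituent favouring the (Z)-enol ether with the tether trans to C7 (silyl enol ether formation).

Step 9
Reactants: 12 the silyloxy diene ester
Product: 13 (2E,5R,8Z,10E)-9-(tert-butyldimethylsilyloxy)-11-methoxy-3,7,7-trimethyl-5-(triethylsilyloxy)dodeca-2,8,10-trien-1-ol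
Conditions: iBu2AlH (2.5 equiv), CH2Cl2, −78 °C; aq. potassium sodium tartrate
Reagents that add atoms: none
Why: 1,2-Reduction of the enoate by the aluminium hydride should give the allylic alcohol, and the silyl enol ether should survive the non-acidic work-up.

Step 10
Reactants: 13 the trienol
Product: 14 (2E,5R,8Z,10E)-9-(tert-butyldimethylsilyloxy)-11-methoxy-3,7,7-trimethyl-5-(triethylsilyloxy)dodeca-2,8,10-trienal
Conditions: MnO2, CH2Cl2, rt; filtration
Reagents that add atoms: none
Why: Neutral, heterogeneous allylic oxidation should give the (E)-enal without touching the electron-rich diene.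

Step 11
Reactants: 14 the trienal
Product: 16 2α-(triethylsilyloxy)-6-(tert-butyldimethylsilyloxy)drima-6,8-dien-11-al (5α-H; 10β-CH3), via methoxy aldehyde cycloadduct 15 (not isolated)
Conditions: toluene (0.005 M), BHT, 2,6-di-tert-butyl-4-methylpyridine (0.1 equiv), 130 °C, sealed tube; then DBU, rt
Reagents that add atoms: none
Why: This is a thermal type 1 intramolecular Diels–Alder reaction of a 1,3,9-decatriene in which the 1-methoxy-3-silyloxy diene (C5=C6–C7=C8) and the tethered (E)-β-methyl enal (C9=C10) combine in a concerted, asynchronous normal-demand [4+2], the doubly donor-activated terminus C5 bonding to the electrophilic β-carbon C10 and C8 bonding to C9; the closest known reaction type is the intramolecular cycloaddition of 1-alkoxy-3-silyloxy dienes with enals in the trans-decalin-forming decatriene series. Ring A closes as the six-membered tether ring (chain C1–C4, with C5–C10 as the fusion bond) and ring B is the new cyclohexene of the [4+2], both bonds forming suprafacially on each partner. C5 and C10 are set by the anti (trans-fused) chair-like transition state, which is the endo mode for the formyl group because the (E)-enal holds CHO cis to the C10 methyl and trans to the tether, while the C2 silyloxy group sits equatorial on the forming chair (an axial one would clash with the C4 and C10 methyl groups) and so relays its configuration to give 5α-H and 10β-CH3. The step needs trans over cis ring fusion and one π-face, and these should be secured by the (Z)-enol ether with the tether on the outside of the diene, the (E)-enal and the equatorial C2 substituent; the tether fixes the regiochemistry, which the diene polarisation also favours. The transient stereocentres C8 and C9 of cycloadduct 15 are erased when DBU expels methanol by E1cB through the aldehyde enolate, which can place the double bond only at C8=C9 because C10 is quaternary.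

Step 12
Reactants: 16 the drimadienal
Product: 17 2α-(triethylsilyloxy)-6-(tert-butyldimethylsilyloxy)-13,14,15,16-tetranorlabda-6,8,11-triene
Conditions: CH3PPh3Br, KOtBu, THF, 0 °C to rt
Reagents that add atoms: methyltriphenylphosphonium bromide, C[P+](c1ccccc1)(c1ccccc1)c1ccccc1.[Br-]
Why: Wittig methylenation with the unhindered ylide should convert the hindered, non-enolizable aldehyde into the vinyl group that carries C11 and C12.

Step 13
Reactants: 18 but-2-yn-1-ol
Product: 19 (but-2-yn-1-yloxy)(tert-butyl)diphenylsilane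
Conditions: TBDPSCl, imidazole, CH2Cl2, rt
Reagents that add atoms: tert-butyl(chloro)diphenylsilane, CC(C)(C)[Si](Cl)(c1ccccc1)c1ccccc1
Why: Standard silylation of the primary alcohol gives a bulky ether that also directs the next step.

Step 14
Reactants: 19 the butynyl silyl ether
Product: 21 tert-butyl{[(2E)-3-iodobut-2-en-1-yl]oxy}diphenylsilane, via alkenylzirconocene chloride 20 (not isolated)
Conditions: Cp2Zr(H)Cl (1.5 equiv), THF, rt to 40 °C; then I2, 0 °C
Reagents that add atoms: iodine, II
Why: syn-Hydrozirconation, equilibrated so that zirconium sits on the carbon next to the small methyl group, followed by iodinolysis with retention, should give the (E)-vinyl iodide that fixes the 13E geometry.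

Step 15
Reactants: 17 the tetranorlabdatriene; 21 the (E)-vinyl iodide
Product: 23 15-(tert-butyldiphenylsilyloxy)-6-(tert-butyldimethylsilyloxy)-2α-(triethylsilyloxy)-(13E)-labda-6,8,13-triene, via B-alkyl-9-BBN adduct 22 (not isolated)
Conditions: 9-BBN, THF, rt; then 21, PdCl2(dppf) (5 mol %), AsPh3, Cs2CO3, DMF/H2O, rt
Reagents that add atoms: none
Why: 9-BBN should add only to the terminal vinyl group (boron on C12), and the B-alkyl Suzuki–Miyaura coupling with retention at the vinyl iodide should form C12–C13 and complete the side chain.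

Step 16
Reactants: 23 the tris-silylated labdatriene
Product: 24 15-(tert-butyldiphenylsilyloxy)-2α-hydroxy-(13E)-labda-8,13-dien-6-one
Conditions: HF·pyridine, pyridine, THF, 0 °C
Reagents that add atoms: none
Why: Buffered fluoride should cleave the silyl dienol ether, with kinetic α-protonation at C7 leaving the tetrasubstituted C8=C9 olefin in place, and the triethylsilyl ether, while the primary tert-butyldiphenylsilyl ether is expected to survive.

Step 17
Reactants: 24 the β,γ-unsaturated hydroxy ketone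
Product: 26 15-(tert-butyldiphenylsilyloxy)-2α,7α-dihydroxy-(13E)-labda-8,13-dien-6-one, via dipotassium dienolate 25 (not isolated)
Conditions: KN(SiMe3)2 (2.3 equiv), THF, −78 °C; then 3-phenyl-2-(phenylsulfonyl)oxaziridine, −78 °C; sat. NH4Cl
Reagents that add atoms: 3-phenyl-2-(phenylsulfonyl)oxaziridine, O=S(=O)(N1OC1c1ccccc1)c1ccccc1
Why: Enolate α-hydroxylation with an N-sulfonyloxaziridine should occur at C7, the α-carbon of the extended enolate, from the α face opposite the axial C10 and C4β methyl groups, giving the 7α alcohol without touching the side-chain olefin.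

Step 18
Reactants: 26 the dihydroxy ketone
Product: 27 15-(tert-butyldiphenylsilyloxy)-(13E)-labda-8,13-diene-2α,6β,7α-triol
Conditions: NaBH4, CeCl3·7H2O, MeOH, −78 to −40 °C
Reagents that add atoms: none
Why: In this Luche-type reduction hydride should reach C6 from the open α face, because the β face is blocked by the syn-axial C4 and C10 methyl groups, giving the axial 6β alcohol trans to the 7α hydroxyl.

Step 19
Reactants: 27 the triol
Product: 28 2α,7α-diacetoxy-15-(tert-butyldiphenylsilyloxy)-(13E)-labda-8,13-dien-6β-ol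
Conditions: Ac2O, pyridine, DMAP (5 mol %), 0 °C to rt
Reagents that add atoms: acetic anhydride, CC(=O)OC(C)=O
Why: The equatorial 2α and allylic 7α hydroxyls should acetylate, while the 6β hydroxyl, syn-axial to two methyl groups, should remain free (site-selective esterification).

Step 20
Reactants: 28 the diacetate
Product: 29 2α,7α-diacetoxy-6β-(3-methylbutanoyloxy)-15-(tert-butyldiphenylsilyloxy)-(13E)-labda-8,13-diene
Conditions: 3-methylbutanoyl chloride (3 equiv), DMAP (1 equiv), pyridine, ClCH2CH2Cl, 60 °C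
Reagents that add atoms: 3-methylbutanoyl chloride, CC(C)CC(Cl)=O
Why: Forcing DMAP-mediated acylation should esterify the hindered axial 6β alcohol, and the trans-diaxial relation to the 7α acetate prevents acyl migration.

Step 21
Reactants: 29 the silyl-protected triester
Product: 30 2α,7α-diacetoxy-6β-(3-methylbutanoyloxy)-(13E)-labda-8,13-dien-15-ol (target)
Conditions: Bu4NF, AcOH, THF, rt
Reagents that add atoms: none
Why: Buffered fluoride desilylation should free the primary allylic alcohol without hydrolysing or migrating the three esters.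

**Compound list**

1 | methyl 3,3-dimethylpent-4-enoate | COC(=O)CC(C)(C)C=C | starting material
2 | methyl 5-(9-borabicyclo[3.3.1]nonan-9-yl)-3,3-dimethylpentanoate | COC(=O)CC(C)(C)CCB1C2CCCC1CCC2 | intermediate
3 | methyl 5-hydroxy-3,3-dimethylpentanoate | COC(=O)CC(C)(C)CCO | intermediate
4 | methyl 3,3-dimethyl-5-oxopentanoate | COC(=O)CC(C)(C)CC=O | intermediate
5 | methyl 3-methylbut-2-enoate | COC(=O)C=C(C)C | starting material
6 | tert-butyl[(1-methoxy-3-methylbuta-1,3-dien-1-yl)oxy]dimethylsilane | COC(O[Si](C)(C)C(C)(C)C)=CC(C)=C | intermediate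
7 | dimethyl (2E,5S)-5-hydroxy-3,7,7-trimethylnon-2-enedioate | COC(=O)/C=C(\C)C[C@@H](O)CC(C)(C)CC(=O)OC | intermediate
8 | methyl (2E)-4-[(2S)-4,4-dimethyl-6-oxooxan-2-yl]-3-methylbut-2-enoate | COC(=O)/C=C(\C)C[C@@H]1CC(C)(C)CC(=O)O1 | intermediate
9 | methyl (2E,5S)-5-hydroxy-3,7,7-trimethyl-9-oxododec-2-en-10-ynoate | COC(=O)/C=C(\C)C[C@@H](O)CC(C)(C)CC(=O)C#CC | intermediate
10 | methyl (2E,5S)-3,7,7-trimethyl-9-oxo-5-(triethylsilyloxy)dodec-2-en-10-ynoate | COC(=O)/C=C(\C)C[C@@H](O[Si](CC)(CC)CC)CC(C)(C)CC(=O)C#CC | intermediate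
11 | methyl (2E,5S,10E)-11-methoxy-3,7,7-trimethyl-9-oxo-5-(triethylsilyloxy)dodeca-2,10-dienoate | COC(=O)/C=C(\C)C[C@@H](O[Si](CC)(CC)CC)CC(C)(C)CC(=O)/C=C(\C)OC | intermediate
12 | methyl (2E,5R,8Z,10E)-9-(tert-butyldimethylsilyloxy)-11-methoxy-3,7,7-trimethyl-5-(triethylsilyloxy)dodeca-2,8,10-trienoate | COC(=O)/C=C(\C)C[C@@H](O[Si](CC)(CC)CC)CC(C)(C)/C=C(O[Si](C)(C)C(C)(C)C)/C=C(\C)OC | intermediate
13 | (2E,5R,8Z,10E)-9-(tert-butyldimethylsilyloxy)-11-methoxy-3,7,7-trimethyl-5-(triethylsilyloxy)dodeca-2,8,10-trien-1-ol | OC/C=C(\C)C[C@@H](O[Si](CC)(CC)CC)CC(C)(C)/C=C(O[Si](C)(C)C(C)(C)C)/C=C(\C)OC | intermediate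
14 | (2E,5R,8Z,10E)-9-(tert-butyldimethylsilyloxy)-11-methoxy-3,7,7-trimethyl-5-(triethylsilyloxy)dodeca-2,8,10-trienal | O=C/C=C(\C)C[C@@H](O[Si](CC)(CC)CC)CC(C)(C)/C=C(O[Si](C)(C)C(C)(C)C)/C=C(\C)OC | intermediate
15 | 8β-methoxy-2α-(triethylsilyloxy)-6-(tert-butyldimethylsilyloxy)drim-6-en-11-al (5α-H, 9α-H, 10β-CH3) | CC[Si](CC)(CC)O[C@H]1CC(C)(C)[C@@H]2C(O[Si](C)(C)C(C)(C)C)=C[C@](C)(OC)[C@H](C=O)[C@@]2(C)C1 | intermediate
16 | 2α-(triethylsilyloxy)-6-(tert-butyldimethylsilyloxy)drima-6,8-dien-11-al (5α-H, 10β-CH3) | CC[Si](CC)(CC)O[C@H]1CC(C)(C)[C@@H]2C(O[Si](C)(C)C(C)(C)C)=CC(C)=C(C=O)[C@@]2(C)C1 | intermediate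
17 | 2α-(triethylsilyloxy)-6-(tert-butyldimethylsilyloxy)-13,14,15,16-tetranorlabda-6,8,11-triene | CC[Si](CC)(CC)O[C@H]1CC(C)(C)[C@@H]2C(O[Si](C)(C)C(C)(C)C)=CC(C)=C(C=C)[C@@]2(C)C1 | intermediate
18 | but-2-yn-1-ol | CC#CCO | starting material
19 | (but-2-yn-1-yloxy)(tert-butyl)diphenylsilane | CC#CCO[Si](c1ccccc1)(c1ccccc1)C(C)(C)C | intermediate
20 | chloro{(2E)-4-[(tert-butyldiphenylsilyl)oxy]but-2-en-2-yl}bis(cyclopentadienyl)zirconium | C/C(=C\CO[Si](c1ccccc1)(c1ccccc1)C(C)(C)C)[Zr](Cl)(C1C=CC=C1)C1C=CC=C1 | intermediate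
21 | tert-butyl{[(2E)-3-iodobut-2-en-1-yl]oxy}diphenylsilane | C/C(I)=C\CO[Si](c1ccccc1)(c1ccccc1)C(C)(C)C | intermediate
22 | 12-(9-borabicyclo[3.3.1]nonan-9-yl)-2α-(triethylsilyloxy)-6-(tert-butyldimethylsilyloxy)-13,14,15,16-tetranorlabda-6,8-diene | CC[Si](CC)(CC)O[C@H]1CC(C)(C)[C@@H]2C(O[Si](C)(C)C(C)(C)C)=CC(C)=C(CCB3C4CCCC3CCC4)[C@@]2(C)C1 | intermediate
23 | 15-(tert-butyldiphenylsilyloxy)-6-(tert-butyldimethylsilyloxy)-2α-(triethylsilyloxy)-(13E)-labda-6,8,13-triene | CC[Si](CC)(CC)O[C@H]1CC(C)(C)[C@@H]2C(O[Si](C)(C)C(C)(C)C)=CC(C)=C(CC/C(C)=C/CO[Si](c3ccccc3)(c3ccccc3)C(C)(C)C)[C@@]2(C)C1 | intermediate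
24 | 15-(tert-butyldiphenylsilyloxy)-2α-hydroxy-(13E)-labda-8,13-dien-6-one | O[C@H]1CC(C)(C)[C@@H]2C(=O)CC(C)=C(CC/C(C)=C/CO[Si](c3ccccc3)(c3ccccc3)C(C)(C)C)[C@@]2(C)C1 | intermediate
25 | dipotassium 2-alkoxide 6,8-dienolate of 24 | [K+].[K+].[O-][C@H]1CC(C)(C)[C@@H]2C([O-])=CC(C)=C(CC/C(C)=C/CO[Si](c3ccccc3)(c3ccccc3)C(C)(C)C)[C@@]2(C)C1 | intermediate
26 | 15-(tert-butyldiphenylsilyloxy)-2α,7α-dihydroxy-(13E)-labda-8,13-dien-6-one | O[C@H]1CC(C)(C)[C@@H]2C(=O)[C@@H](O)C(C)=C(CC/C(C)=C/CO[Si](c3ccccc3)(c3ccccc3)C(C)(C)C)[C@@]2(C)C1 | intermediate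
27 | 15-(tert-butyldiphenylsilyloxy)-(13E)-labda-8,13-diene-2α,6β,7α-triol | O[C@H]1CC(C)(C)[C@@H]2[C@H](O)[C@@H](O)C(C)=C(CC/C(C)=C/CO[Si](c3ccccc3)(c3ccccc3)C(C)(C)C)[C@@]2(C)C1 | intermediate
28 | 2α,7α-diacetoxy-15-(tert-butyldiphenylsilyloxy)-(13E)-labda-8,13-dien-6β-ol | CC(=O)O[C@H]1CC(C)(C)[C@@H]2[C@H](O)[C@@H](OC(C)=O)C(C)=C(CC/C(C)=C/CO[Si](c3ccccc3)(c3ccccc3)C(C)(C)C)[C@@]2(C)C1 | intermediate
29 | 2α,7α-diacetoxy-6β-(3-methylbutanoyloxy)-15-(tert-butyldiphenylsilyloxy)-(13E)-labda-8,13-diene | CC(=O)O[C@H]1CC(C)(C)[C@@H]2[C@H](OC(=O)CC(C)C)[C@@H](OC(C)=O)C(C)=C(CC/C(C)=C/CO[Si](c3ccccc3)(c3ccccc3)C(C)(C)C)[C@@]2(C)C1 | intermediate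
30 | 2α,7α-diacetoxy-6β-(3-methylbutanoyloxy)-(13E)-labda-8,13-dien-15-ol | CC(=O)O[C@H]1CC(C)(C)[C@@H]2[C@H](OC(=O)CC(C)C)[C@@H](OC(C)=O)C(C)=C(CC/C(C)=C/CO)[C@@]2(C)C1 | target

**Step count**

Total steps: 21. Longest linear sequence: 18 (steps 1, 2, 4–12 and 15–21).

**Steps most likely to fail**

1. Step 11. The cycloaddition may be too slow, because the diene carries an inside methyl group on C8 and the dienophile is β,β-disubstituted, so that thermal desilylation or enal isomerization competes. The endo/anti preference may also be incomplete, leading to cis ring fusion. The fallback replaces the pericyclic step by a two-stage polar annulation that sets out from 14. Me2AlCl in CH2Cl2 at −78 °C should promote an intramolecular Mukaiyama–Michael addition of the silyl enol ether carbon C5 to the enal β-carbon C10, giving after aqueous work-up the ring A keto aldehyde (1S,2R,4S)-configured 2-(2-oxoethyl)-2,6,6-trimethyl-4-(triethylsilyloxy)cyclohexyl (E)-β-methoxy enone F1. Pyrrolidine and AcOH in benzene at 60 °C should then close ring B by enamine addition to the β-methoxy enone with loss of methanol, giving 6-oxo-2α-(triethylsilyloxy)drim-7-en-11-al F2. TBSOTf and Et3N in CH2Cl2 should silylate the ring ketone with deprotonation at the doubly activated C9 and return the route at 16.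

2. Step 8. Enolization may go astray: γ-deprotonation at the C8 methyl group or at the enoate, or an E/Z mixture at the new enol ether, would give isomeric dienes that cannot cyclize as planned. The fallback sets out from 10 and uses an amino diene, whose vinylogous amide precursor is deprotonated cleanly at the α' position. Pyrrolidine adds to the ynone to give the (E)-enaminone F3. KN(SiMe3)2 and TBSCl give the 1-amino-3-silyloxy diene ester F4. iBu2AlH gives the allylic alcohol F5, and SO3·pyridine, DMSO and iPr2NEt (Parikh–Doering oxidation) give the enal F6. F6 should cyclize below 80 °C to the 8β-pyrrolidinyl cycloadduct F7, which loses pyrrolidine on silica gel or with AcOH and comes back to the route at 16.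

3. Step 20. Acylation of the 6β alcohol, which is syn-axial to two methyl groups, may stall, and forcing may cause acyl scrambling or loss of the allylic acetate. The fallback sets out from 26 and acylates at the metal alkoxide stage. Ac2O and pyridine give the 2α,7α-diacetoxy ketone F8. LiAlH(OtBu)3 in THF at −78 °C should reduce C6 from the α face, and the resulting alkoxide is trapped in the same flask with 3-methylbutanoic anhydride and DMAP (reductive acylation), which returns the route at 29.

**Further compounds**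

F1 | step 11 | (E)-4-methoxy-1-[(1S,2R,4S)-2-(2-oxoethyl)-2,6,6-trimethyl-4-(triethylsilyloxy)cyclohexyl]pent-3-en-2-one-type keto aldehyde (ring A closed, C5–C10 formed) | CC[Si](CC)(CC)O[C@H]1CC(C)(C)[C@H](C(=O)/C=C(\C)OC)[C@@](C)(CC=O)C1
F2 | step 11 | 6-oxo-2α-(triethylsilyloxy)drim-7-en-11-al | CC[Si](CC)(CC)O[C@H]1CC(C)(C)[C@@H]2C(=O)C=C(C)C(C=O)[C@@]2(C)C1
F3 | step 8 | methyl (2E,5S,10E)-3,7,7-trimethyl-9-oxo-11-(pyrrolidin-1-yl)-5-(triethylsilyloxy)dodeca-2,10-dienoate | COC(=O)/C=C(\C)C[C@@H](O[Si](CC)(CC)CC)CC(C)(C)CC(=O)/C=C(\C)N1CCCC1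
F4 | step 8 | methyl (2E,8Z,10E)-9-(tert-butyldimethylsilyloxy)-3,7,7-trimethyl-11-(pyrrolidin-1-yl)-5-(triethylsilyloxy)dodeca-2,8,10-trienoate | COC(=O)/C=C(\C)C[C@@H](O[Si](CC)(CC)CC)CC(C)(C)/C=C(O[Si](C)(C)C(C)(C)C)/C=C(\C)N1CCCC1
F5 | step 8 | (2E,8Z,10E)-9-(tert-butyldimethylsilyloxy)-3,7,7-trimethyl-11-(pyrrolidin-1-yl)-5-(triethylsilyloxy)dodeca-2,8,10-trien-1-ol | OC/C=C(\C)C[C@@H](O[Si](CC)(CC)CC)CC(C)(C)/C=C(O[Si](C)(C)C(C)(C)C)/C=C(\C)N1CCCC1
F6 | step 8 | (2E,8Z,10E)-9-(tert-butyldimethylsilyloxy)-3,7,7-trimethyl-11-(pyrrolidin-1-yl)-5-(triethylsilyloxy)dodeca-2,8,10-trienal | O=C/C=C(\C)C[C@@H](O[Si](CC)(CC)CC)CC(C)(C)/C=C(O[Si](C)(C)C(C)(C)C)/C=C(\C)N1CCCC1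
F7 | step 8 | 8β-(pyrrolidin-1-yl)-2α-(triethylsilyloxy)-6-(tert-butyldimethylsilyloxy)drim-6-en-11-al | CC[Si](CC)(CC)O[C@H]1CC(C)(C)[C@@H]2C(O[Si](C)(C)C(C)(C)C)=C[C@](C)(N3CCCC3)[C@H](C=O)[C@@]2(C)C1
F8 | step 20 | 2α,7α-diacetoxy-15-(tert-butyldiphenylsilyloxy)-(13E)-labda-8,13-dien-6-one | CC(=O)O[C@H]1CC(C)(C)[C@@H]2C(=O)[C@@H](OC(C)=O)C(C)=C(CC/C(C)=C/CO[Si](c3ccccc3)(c3ccccc3)C(C)(C)C)[C@@]2(C)C1
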